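## Structural features

The target is a (2S)-flavanone. Ring A is a phloroglucinol-type benzene fused to the dihydropyranone ring C (O1, C2, C3, C4, C4a, C8a), and C2 carries the 4-hydroxyphenyl ring B. C6 of ring A lies between the 5- and 7-hydroxyls and para to C8a, and is bonded to C2' of an N-methylpiperidine, so only C8 of ring A bears hydrogen. The two stereocentres, C2 (S) and C2' (R), are both benzylic but sit on opposite sides of ring A; they are not adjacent, neither can direct the other, and each needs its own source of asymmetry. Three features are fragile:
- a 5-hydroxyflavanone opens to the chalcone with base, which racemises C2 and, on reclosure through the 5-oxygen, moves the piperidine from C6 to C8;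
- the C2'–N bond is a benzylic amine on a trioxygenated ring and can ionise in strong acid or on heating once ortho or para hydroxyls are free;
- the basic nitrogen quenches acid catalysts unless it is masked.

The real difficulty is to make O1 the oxygen para (not ortho) to the piperidine, to set C2 absolutely without help from C2', and to unmask three phenols and the amine last under neutral conditions. The key step uses the fact that O1–C8a–C4a–C4 of ring C is the oxadiene of an ortho-quinone methide derived from a salicylaldehyde, and that C3–C2 with ring B is a styrene, so ring C and C2 arise in one cycloaddition.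

## Logic of the disconnections

22 ⇒ 21. The three O–benzyl bonds are cut last. The free phenols (base-labile C2, retro-Mannich at C2') are thereby absent from every earlier step. The forward step must be a neutral reductive cleavage that spares the benzylic C2–O1 and C2'–N bonds and the ketone.

21 ⇒ 20 ⇒ 19. The C4 carbonyl is traced back to the C4 alcohol and then to the C4 methyl ether. No skeletal bond is cut; the gain is that C4 stays at an ether level, inert to hydride, while nitrogen is adjusted, and its configuration needs no control here. The forward steps demand an exchange at C4 that avoids elimination towards C3 and ionisation at C2, and an oxidant that leaves the tertiary amine alone.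

19 ⇒ 18. The N-methyl group is traced to an N-methoxycarbonyl group. The carbamate keeps nitrogen non-basic for the acid-catalysed key step and its carbon becomes the methyl group, so no separate methylation is needed. The forward step is a hydride reduction that must tolerate benzylic ethers.

18 ⇒ 13 + 15. C4–C3 and O1–C2 are cut, opening ring C into a salicylaldehyde and a styrene. This removes one ring and two stereocentres in one operation and leaves two achiral-at-ring-C fragments. The forward step must control C2 through a chiral counter-anion, and the substrate must offer exactly one free hydroxyl, the one next to the formyl group and para to the piperidine.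

13 ⇒ 12. The aryl–CHO bond is cut. The para position of the phenol is occupied and its two ortho positions are equivalent by rotation about the aryl–C2' bond, so no regioisomer can form. The demand is mono-formylation only.

12 ⇒ 10 (through 11). The N–CO2Me bond is cut, and the N–S and O–CH2OMe bonds are restored. One acid treatment removes auxiliary and acetal together, and the amine exists only as its salt until it is acylated, so the free para-hydroxybenzylamine is never heated. The demand is acylation at nitrogen and not at oxygen.

10 ⇒ 9. The N–C6' bond is cut. The piperidine closes by intramolecular alkylation of the sulfinamide nitrogen, which requires that the primary chloride has survived the organomagnesium step.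

9 ⇒ 6 + 7 (through 8). The C2'–C3' bond is cut. C2' is created by adding a four-carbon nucleophile to a sulfinyl aldimine, which reduces the problem to an aryl aldehyde, an auxiliary and a dihalide. The demand is facial control by the sulfur auxiliary despite two ortho substituents.

6 ⇒ 4 + 5. The C=N bond is cut, a plain condensation that needs a dehydrating Lewis acid because the aldehyde is hindered and electron-rich.

4 ⇒ 3 ⇒ 1. The O–CH2OMe bond and then the aryl–CHO bond are cut. Formylating, para to the free hydroxyl, a phenol whose other two oxygens are already benzylated distinguishes the oxygen that will become O1 without any selective protection of a triol. The demand is para over ortho selectivity; the temporary acetal is chosen because it falls in the same acid step as the auxiliary.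

15 ⇒ 14. The C=C bond is cut (one-carbon olefination), so ring B comes from a stable aldehyde and the acid-sensitive styrene is made just before use.

## Other disconnections considered

Alternative 1: The cut is N–C2'. In the forward step a bulky BINOL-derived chiral phosphoric acid dehydrates the acyclic benzylic alcohol A1 to an ortho-quinone methide, and the tethered carbamate nitrogen closes the piperidine (6-exo-trig) to give A2.
- In favour: the step is catalytic and needs no stoichiometric auxiliary. The nucleophile is tethered and has an N–H that can bind the phosphate, which is the two-point binding that chiral-acid methide chemistry normally relies on. On mechanistic precedent this is better than step 9, where 15 offers no such handle. The two phenols flanking the reacting carbon are equivalent, so the step poses no regiochemical question, which is equal to the chosen plan.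
- Against: A2 keeps free hydroxyls ortho to the new C–N bond, so the same acid can re-form the methide and erode the configuration. A carbamate nitrogen is a weak nucleophile, and the electron-rich ring of a second molecule can compete for the methide. The protection pattern of A2 is the inverse of what ring C needs, since the oxygen para to the piperidine is silylated and the flanking ones are free; bis-benzylation and desilylation would be needed to reach 12.
- Comparison: structurally this addresses only C2' and leaves ring C and C2 to be built afterwards, so it competes with steps 3–6 and not with step 9. Its step count to 12 is not lower once A1 has been assembled. Its stereocontrol is more elegant but less secure than the auxiliary addition of step 4, whose diastereomers can be separated.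

Alternative 2: The cuts are C2'–N and N–C6'. In the forward step an (R)-selective, pyridoxal-phosphate-dependent amine transaminase with a sacrificial amine donor converts the chloroketone A3 into the primary amine, which displaces chloride (6-exo-tet) to give the piperidine A4.
- In favour: one aqueous operation sets C2' and closes the ring, with no auxiliary and no cryogenic organometallic step. Where the enzyme accepts its substrate the enantiopurity is usually very high; on selectivity and atom economy this is potentially better than steps 3–5, and A3 is about as accessible as 6.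
- Against: the carbonyl of A3 is flanked by two ortho-alkoxy groups and a chloroalkyl chain, so both substituents are large and the aryl ketone is twisted. Transaminases generally require one small substituent, so enzyme screening or engineering is a precondition and not a detail. The acetal groups flanking the piperidine in A4 would not survive the strong acid and methanol of step 9, and the benzyl group sits on the oxygen that must be free; a protecting-group exchange of several steps would follow.
- Comparison: it delivers the same kind of piperidine as 10 with equal regiochemical meaning. Mechanistically the control is independent of the substrate's chelating groups, which is an advantage over step 4. Step economy is at best equal after the exchange of protecting groups, and predictability is lower.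

Alternative 3: The cuts are three C–C bonds of ring A. In the forward step heating the cyclobutenone A5 with the siloxyalkyne A6 (prepared from (R)-pipecolic acid A7) gives a vinylketene, a [2+2] adduct, a dienylketene and, after 6π closure and tautomerisation, the phenol A8.
- In favour: C2' comes from the chiral pool, so no asymmetric step is needed for it; on certainty of configuration this is better than step 4, provided nothing epimerises. The regiochemistry of the benzannulation is dictated by the pericyclic sequence and needs no catalyst, and ring A arrives with its three oxygens differentiated.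
- Against: A7 is the unnatural enantiomer. Its conversion into A6 passes through strongly basic ynolate chemistry next to the α-amino stereocentre. The differentiation delivered is the wrong one: the free hydroxyl of A8 flanks the piperidine, whereas O1 must be the para oxygen (here benzylated), so ring closure on the free hydroxyl would lead to the C8 isomer and the groups would have to be permuted. The tert-butyl carbamate would not survive the acid of step 9 and would have to be exchanged.
- Comparison: structurally it builds a ring that the chosen plan buys ready-made. Mechanistically it is sound and equal in predictability. In step count it is clearly longer, because both coupling partners and the protecting-group permutation must be added.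

Key step: step 9

Remarks on the chemistry:
- The configurations of 13 ((R) at C2') and 18 ((2S,4S), (R) at C2') were checked against the target and are consistent; (S)-configured sulfur leads to (R)-C2' by the chelate model.
- Whichever enantiomer of the phosphoramide gives (2S)-18 is used; nothing else changes with that choice.
- 18 and 19 are written as the 2,4-cis isomers.
- 1 is taken as a catalogue compound.

Step 1
Reactants: 1 3,5-bis(benzyloxy)phenol
Product: 3 2,6-bis(benzyloxy)-4-hydroxybenzaldehyde, via iminium dichlorophosphate 2 (not isolated)
Conditions: POCl3, DMF, MeCN, 0 °C → rt; then H2O, 50 °C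
Reagents that add atoms: N,N-dimethylformamide, CN(C)C=O (formyl carbon); water, O (carbonyl oxygen)
Why: Vilsmeier–Haack formylation; the chloroiminium ion should attack para to the free hydroxyl, between the two benzyloxy groups, as is usual for 3,5-dialkoxyphenols, and the hydrogen-bonded ortho isomer expected as the minor product is less polar and is removed by crystallisation or chromatography.

Step 2
Reactants: 3 2,6-bis(benzyloxy)-4-hydroxybenzaldehyde
Product: 4 2,6-bis(benzyloxy)-4-(methoxymethoxy)benzaldehyde
Conditions: MOMCl, i-Pr2NEt, CH2Cl2, 0 °C → rt
Reagents that add atoms: chloromethyl methyl ether, COCCl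
Why: O-alkylation of an acidic para-hydroxybenzaldehyde; the acetal withstands the organomagnesium and amide-base steps and is cleaved later by the same acid that removes the auxiliary.

Step 3
Reactants: 4 2,6-bis(benzyloxy)-4-(methoxymethoxy)benzaldehyde; 5 (S)-2-methylpropane-2-sulfinamide
Product: 6 (S)-N-{(E)-[2,6-bis(benzyloxy)-4-(methoxymethoxy)phenyl]methylidene}-2-methylpropane-2-sulfinamide
Conditions: Ti(OEt)4, THF, 65 °C
Reagents that add atoms: none
Why: Titanium-mediated condensation of an aldehyde with tert-butanesulfinamide; Ti(OEt)4 activates the hindered carbonyl and takes up the water, the (E)-aldimine is the only geometry expected, and sulfur is not touched.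

Step 4
Reactants: 6 (S)-N-{(E)-[2,6-bis(benzyloxy)-4-(methoxymethoxy)phenyl]methylidene}-2-methylpropane-2-sulfinamide; 7 1-bromo-4-chlorobutane
Product: 9 (S)-N-{(1R)-1-[2,6-bis(benzyloxy)-4-(methoxymethoxy)phenyl]-5-chloropentyl}-2-methylpropane-2-sulfinamide, via 4-chlorobutylmagnesium bromide 8 (not isolated)
Conditions: 7, Mg, THF, rt; then 6, CH2Cl2, −48 °C → −20 °C
Reagents that add atoms: none
Why: Grignard 1,2-addition to an N-tert-butanesulfinyl aldimine; magnesium inserts only into the C–Br bond of 7, and in the non-coordinating solvent it bridges sulfinyl oxygen and imine nitrogen in a six-membered chair (Zimmerman–Traxler-type) transition state with the tert-butyl group equatorial, so the (S)-sulfur centre should direct the alkyl group to the face that gives (R)-C2'; the minor diastereomer is separable at this stage.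

Step 5
Reactants: 9 (S)-N-{(1R)-1-[2,6-bis(benzyloxy)-4-(methoxymethoxy)phenyl]-5-chloropentyl}-2-methylpropane-2-sulfinamide
Product: 10 (2R)-2-[2,6-bis(benzyloxy)-4-(methoxymethoxy)phenyl]-1-[(S)-tert-butylsulfinyl]piperidine
Conditions: KN(SiMe3)2, THF, 0 °C → rt
Reagents that add atoms: none
Why: Intramolecular N-alkylation (6-exo-tet SN2) of the potassium sulfinamide on the primary chloride; the stereocentre is not involved, and closing the ring while nitrogen is still sulfinylated avoids heating a free para-hydroxybenzylamine later.

Step 6
Reactants: 10 (2R)-2-[2,6-bis(benzyloxy)-4-(methoxymethoxy)phenyl]-1-[(S)-tert-butylsulfinyl]piperidine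
Product: 12 methyl (R)-2-[2,6-bis(benzyloxy)-4-hydroxyphenyl]piperidine-1-carboxylate, via piperidine phenol hydrochloride 11 (not isolated)
Conditions: HCl, MeOH, rt → 40 °C; evaporate; then ClCO2Me, NaHCO3, THF/H2O, 0 °C
Reagents that add atoms: methyl chloroformate, COC(=O)Cl
Why: Acidolysis cleaves the N–S bond and the methoxymethyl acetal in one operation while the amine is held as its ammonium salt, which does not ionise at C2'; Schotten–Baumann acylation then occurs at nitrogen because bicarbonate does not ionise the phenol, and the carbamate is both the non-basic form needed in step 9 and the latent N-methyl group.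

Step 7
Reactants: 12 methyl (R)-2-[2,6-bis(benzyloxy)-4-hydroxyphenyl]piperidine-1-carboxylate
Product: 13 methyl (R)-2-[2,6-bis(benzyloxy)-3-formyl-4-hydroxyphenyl]piperidine-1-carboxylate
Conditions: MgCl2, Et3N, (CH2O)n, MeCN, 80 °C
Reagents that add atoms: formaldehyde (as paraformaldehyde), C=O
Why: Magnesium-mediated ortho-formylation of a phenol (Casnati–Skattebøl); formaldehyde is delivered inside the magnesium phenoxide chelate to the ortho carbon and a second formaldehyde accepts hydride, and since the para position is blocked and the two ortho positions are equivalent only one regioisomer can form.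

Step 8
Reactants: 14 4-(benzyloxy)benzaldehyde
Product: 15 1-(benzyloxy)-4-ethenylbenzene
Conditions: Ph3PCH3Br, KOt-Bu, THF, 0 °C → rt
Reagents that add atoms: methyltriphenylphosphonium bromide, C[P+](c1ccccc1)(c1ccccc1)c1ccccc1.[Br-]
Why: Wittig methylenation of an aromatic aldehyde with a non-stabilised ylide; the styrene is used soon after purification because it is prone to acid-induced oligomerisation.

Step 9
Reactants: 13 methyl (R)-2-[2,6-bis(benzyloxy)-3-formyl-4-hydroxyphenyl]piperidine-1-carboxylate; 15 1-(benzyloxy)-4-ethenylbenzene
Product: 18 methyl (2R)-2-{(2S,4S)-5,7-bis(benzyloxy)-2-[4-(benzyloxy)phenyl]-4-methoxy-3,4-dihydro-2H-chromen-6-yl}piperidine-1-carboxylate, via dimethyl acetal 16 (not isolated), via methoxy ortho-quinone methide 17 (not isolated)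
Conditions: HC(OMe)3, 3,3'-bis(2,4,6-triisopropylphenyl)-1,1'-binaphthyl-2,2'-diyl N-triflylphosphoramide (10 mol%, the enantiomer that gives (2S)-18), 4 Å MS, toluene/CH2Cl2, rt; then 15, −40 °C
Reagents that add atoms: trimethyl orthoformate, COC(OC)OC
Why: Proposed new method: the acid exchanges the formyl group of 13 with the orthoformate to acetal 16, which loses methanol to the O-protonated 4-methoxy ortho-quinone methide 17 hydrogen-bonded to the chiral phosphoramide anion; the terminal carbon of 15 attacks the methide carbon (C4–C3) and the ring oxygen then closes on the 4-benzyloxybenzylic carbon (O1–C2) in an asynchronous inverse-demand hetero-[4+2] step that restores the aromaticity of ring A. The closest known reaction types are the achiral acid-catalysed three-component union of salicylaldehydes, orthoformates and styrenes to 2-aryl-4-methoxychromans and the chiral N-triflylphosphoramide-catalysed cycloaddition of styrenes to 4-aryl ortho-quinone methides; new here is chiral-anion control of a 4-alkoxy methide on a trioxygenated ring. Ring C closes by [4+2] cycloaddition, the O1–C2 bond forming last as a 6-endo capture of the benzylic cation by the phenolic oxygen. C2 is controlled by the chiral anion, which fixes the face of the methide carbon, while an endo approach of ring B (2,4-cis) places C2 in the (S) configuration; both facial and endo selectivity are therefore needed, because a cis/trans mixture would become a mixture at C2 once C4 is oxidised. C4 is set by the same ion pair and its configuration is erased in step 12, and C2' is a spectator. Regioselectivity (O1 para to the piperidine) is secured by the substrate, since the only free hydroxyl is the one next to the formyl group, and the carbamate keeps nitrogen from quenching the acid. Low temperature, a non-polar medium and a low acid loading are chosen to keep the adduct from re-ionising at C2 and the styrene from oligomerising.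

Step 10
Reactants: 18 methyl (2R)-2-{(2S,4S)-5,7-bis(benzyloxy)-2-[4-(benzyloxy)phenyl]-4-methoxy-3,4-dihydro-2H-chromen-6-yl}piperidine-1-carboxylate
Product: 19 (2S,4S)-5,7-bis(benzyloxy)-2-[4-(benzyloxy)phenyl]-4-methoxy-6-[(2R)-1-methylpiperidin-2-yl]-3,4-dihydro-2H-chromene
Conditions: LiAlH4, THF, 65 °C
Reagents that add atoms: none
Why: Hydride reduction of a methyl carbamate to the N-methyl amine through formamide and iminium stages; the C4 methyl ether keeps ring C inert to hydride, and benzyl ethers and both stereocentres are untouched.

Step 11
Reactants: 19 (2S,4S)-5,7-bis(benzyloxy)-2-[4-(benzyloxy)phenyl]-4-methoxy-6-[(2R)-1-methylpiperidin-2-yl]-3,4-dihydro-2H-chromene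
Product: 20 (2S)-5,7-bis(benzyloxy)-2-[4-(benzyloxy)phenyl]-6-[(2R)-1-methylpiperidin-2-yl]-3,4-dihydro-2H-chromen-4-ol (both C4 epimers)
Conditions: 0.5 M HCl, THF/H2O, 0 °C → rt
Reagents that add atoms: water, O
Why: Acid-catalysed SN1 exchange of a benzylic ether activated by three ring oxygens, the C4 cation being captured by the large excess of water while the amine is protonated and inert; the C4 epimers are not separated because the centre disappears in step 12, and cold dilute acid with short contact is used to limit elimination towards C3 and ionisation at C2.

Step 12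
Reactants: 20 (2S)-5,7-bis(benzyloxy)-2-[4-(benzyloxy)phenyl]-6-[(2R)-1-methylpiperidin-2-yl]-3,4-dihydro-2H-chromen-4-ol
Product: 21 (2S)-5,7-bis(benzyloxy)-2-[4-(benzyloxy)phenyl]-6-[(2R)-1-methylpiperidin-2-yl]-2,3-dihydro-4H-chromen-4-one
Conditions: MnO2, CH2Cl2, rt
Reagents that add atoms: none
Why: Oxidation of an electron-rich benzylic alcohol with activated MnO2 under neutral heterogeneous conditions; both C4 epimers converge on one ketone, the tertiary amine reacts far more slowly, and no base is present that could open the flavanone at C2.

Step 13
Reactants: 21 (2S)-5,7-bis(benzyloxy)-2-[4-(benzyloxy)phenyl]-6-[(2R)-1-methylpiperidin-2-yl]-2,3-dihydro-4H-chromen-4-one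
Product: 22 (2S)-5,7-dihydroxy-2-(4-hydroxyphenyl)-6-[(2R)-1-methylpiperidin-2-yl]-2,3-dihydro-4H-chromen-4-one
Conditions: H2 (1 atm), Pd/C, EtOAc/MeOH, rt
Reagents that add atoms: none
Why: Hydrogenolysis of three aryl benzyl ethers over Pd/C in neutral medium at ambient pressure; these cleave faster than the benzylic C2–O1 and C2'–N bonds or the aryl ketone, the reaction is stopped after three equivalents of hydrogen, and the product is isolated cold without base.

Compound list

1 | 3,5-bis(benzyloxy)phenol | Oc1cc(OCc2ccccc2)cc(OCc2ccccc2)c1 | starting material
2 | N-{[2,6-bis(benzyloxy)-4-hydroxyphenyl]methylidene}-N-methylmethanaminium dichlorophosphate | C[N+](C)=Cc1c(OCc2ccccc2)cc(O)cc1OCc1ccccc1.[O-]P(Cl)(Cl)=O | intermediate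
3 | 2,6-bis(benzyloxy)-4-hydroxybenzaldehyde | O=Cc1c(OCc2ccccc2)cc(O)cc1OCc1ccccc1 | intermediate
4 | 2,6-bis(benzyloxy)-4-(methoxymethoxy)benzaldehyde | COCOc1cc(OCc2ccccc2)c(C=O)c(OCc2ccccc2)c1 | intermediate
5 | (S)-2-methylpropane-2-sulfinamide | CC(C)(C)[S@](=O)N | starting material
6 | (S)-N-{(E)-[2,6-bis(benzyloxy)-4-(methoxymethoxy)phenyl]methylidene}-2-methylpropane-2-sulfinamide | CC(C)(C)[S@](=O)/N=C/c1c(OCc2ccccc2)cc(OCOC)cc1OCc1ccccc1 | intermediate
7 | 1-bromo-4-chlorobutane | ClCCCCBr | starting material
8 | 4-chlorobutylmagnesium bromide | ClCCCC[Mg]Br | intermediate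
9 | (S)-N-{(1R)-1-[2,6-bis(benzyloxy)-4-(methoxymethoxy)phenyl]-5-chloropentyl}-2-methylpropane-2-sulfinamide | CC(C)(C)[S@](=O)N[C@H](CCCCCl)c1c(OCc2ccccc2)cc(OCOC)cc1OCc1ccccc1 | intermediate
10 | (2R)-2-[2,6-bis(benzyloxy)-4-(methoxymethoxy)phenyl]-1-[(S)-tert-butylsulfinyl]piperidine | CC(C)(C)[S@](=O)N1CCCC[C@@H]1c1c(OCc2ccccc2)cc(OCOC)cc1OCc1ccccc1 | intermediate
11 | (R)-3,5-bis(benzyloxy)-4-(piperidin-2-yl)phenol hydrochloride | N1CCCC[C@@H]1c1c(OCc2ccccc2)cc(O)cc1OCc1ccccc1.Cl | intermediate
12 | methyl (R)-2-[2,6-bis(benzyloxy)-4-hydroxyphenyl]piperidine-1-carboxylate | COC(=O)N1CCCC[C@@H]1c1c(OCc2ccccc2)cc(O)cc1OCc1ccccc1 | intermediate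
13 | methyl (R)-2-[2,6-bis(benzyloxy)-3-formyl-4-hydroxyphenyl]piperidine-1-carboxylate | COC(=O)N1CCCC[C@@H]1c1c(OCc2ccccc2)cc(O)c(C=O)c1OCc1ccccc1 | intermediate
14 | 4-(benzyloxy)benzaldehyde | O=Cc1ccc(OCc2ccccc2)cc1 | starting material
15 | 1-(benzyloxy)-4-ethenylbenzene | C=Cc1ccc(OCc2ccccc2)cc1 | intermediate
16 | methyl (R)-2-[2,6-bis(benzyloxy)-3-(dimethoxymethyl)-4-hydroxyphenyl]piperidine-1-carboxylate | COC(=O)N1CCCC[C@@H]1c1c(OCc2ccccc2)cc(O)c(C(OC)OC)c1OCc1ccccc1 | intermediate
17 | methyl (R)-2-[2,6-bis(benzyloxy)-3-(methoxymethylidene)-4-oxocyclohexa-1,5-dien-1-yl]piperidine-1-carboxylate (present as its O-protonated ion pair) | COC(=O)N1CCCC[C@@H]1C1=C(OCc2ccccc2)C(=COC)C(=O)C=C1OCc1ccccc1 | intermediate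
18 | methyl (2R)-2-{(2S,4S)-5,7-bis(benzyloxy)-2-[4-(benzyloxy)phenyl]-4-methoxy-3,4-dihydro-2H-chromen-6-yl}piperidine-1-carboxylate | COC(=O)N1CCCC[C@@H]1c1c(OCc2ccccc2)cc2c(c1OCc1ccccc1)[C@@H](OC)C[C@@H](c1ccc(OCc3ccccc3)cc1)O2 | intermediate
19 | (2S,4S)-5,7-bis(benzyloxy)-2-[4-(benzyloxy)phenyl]-4-methoxy-6-[(2R)-1-methylpiperidin-2-yl]-3,4-dihydro-2H-chromene | CN1CCCC[C@@H]1c1c(OCc2ccccc2)cc2c(c1OCc1ccccc1)[C@@H](OC)C[C@@H](c1ccc(OCc3ccccc3)cc1)O2 | intermediate
20 | (2S)-5,7-bis(benzyloxy)-2-[4-(benzyloxy)phenyl]-6-[(2R)-1-methylpiperidin-2-yl]-3,4-dihydro-2H-chromen-4-ol (both C4 epimers) | CN1CCCC[C@@H]1c1c(OCc2ccccc2)cc2c(c1OCc1ccccc1)C(O)C[C@@H](c1ccc(OCc3ccccc3)cc1)O2 | intermediate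
21 | (2S)-5,7-bis(benzyloxy)-2-[4-(benzyloxy)phenyl]-6-[(2R)-1-methylpiperidin-2-yl]-2,3-dihydro-4H-chromen-4-one | CN1CCCC[C@@H]1c1c(OCc2ccccc2)cc2c(c1OCc1ccccc1)C(=O)C[C@@H](c1ccc(OCc3ccccc3)cc1)O2 | intermediate
22 | (2S)-5,7-dihydroxy-2-(4-hydroxyphenyl)-6-[(2R)-1-methylpiperidin-2-yl]-2,3-dihydro-4H-chromen-4-one | CN1CCCC[C@@H]1c1c(O)cc2c(c1O)C(=O)C[C@@H](c1ccc(O)cc1)O2 | target

Total step count: 13. Longest linear sequence: 12 steps (1 to 22 through steps 1–7 and 9–13); step 8 is a one-step side branch.

Least certain steps

Step 9 (key step, proposed new method).
- What may go wrong: poor facial or endo selectivity, because the styrene has no second binding point to the chiral anion. The C2 configuration may also erode, because the adduct is a 4-alkoxybenzylic ether that the acid can re-ionise, and once ionisation is reversible the ratio drifts towards the near-equal thermodynamic mixture. The electron-rich styrene may oligomerise cationically, and the methide may react sluggishly because three ring oxygens stabilise it heavily.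
- Fallback (known chemistry; C2 is set by a metal-catalysed conjugate addition instead): it sets out from 13 and returns at 20. Addition of MeMgBr to 13 in THF at 0 °C should give the secondary alcohol methyl (2R)-2-[2,6-bis(benzyloxy)-4-hydroxy-3-(1-hydroxyethyl)phenyl]piperidine-1-carboxylate F1. MnO2 oxidation gives the ortho-hydroxyacetophenone methyl (R)-2-[3-acetyl-2,6-bis(benzyloxy)-4-hydroxyphenyl]piperidine-1-carboxylate F2. Condensation with N,N-dimethylformamide dimethyl acetal gives the enaminone methyl (R)-2-{2,6-bis(benzyloxy)-3-[(2E)-3-(dimethylamino)prop-2-enoyl]-4-hydroxyphenyl}piperidine-1-carboxylate F3, and acid closes it to the chromone methyl (R)-2-[5,7-bis(benzyloxy)-4-oxo-4H-chromen-6-yl]piperidine-1-carboxylate F4. Asymmetric 1,4-addition of 4-(benzyloxy)phenylboronic acid under monovalent rhodium catalysis ([Rh(C2H4)2Cl]2 with a chiral diene or bisphosphine whose enantiomer is chosen for the (2S) adduct, aqueous KOH, dioxane) gives the flavanone methyl (2R)-2-{(2S)-5,7-bis(benzyloxy)-2-[4-(benzyloxy)phenyl]-4-oxo-3,4-dihydro-2H-chromen-6-yl}piperidine-1-carboxylate F5. LiAlH4 then reduces ketone and carbamate together to 20.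

Step 11.
- What may go wrong: the C4 cation may lose a C3 proton (elimination to the 2H-chromene) instead of taking up water, and acid-induced opening of the O1–C2 bond would epimerise C2; both arise because the cation is long-lived on this electron-rich ring.
- Fallback (oxidative instead of solvolytic): it sets out from 19 and returns at 21, bypassing 20. 19 is converted into its trifluoroacetate salt, which shields the amine from oxidation, and treated with DDQ in wet CH2Cl2; hydride abstraction from C4, capture by water and loss of methanol should give the ketone in one operation, as in the oxidative cleavage of activated benzylic ethers.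

Step 4.
- What may go wrong: loss of facial selectivity if an ortho-benzyloxy oxygen competes with the sulfinyl oxygen for magnesium, and incomplete addition or imine reduction by β-hydride transfer because the aldimine is doubly ortho-substituted.
- Fallback (catalyst control on a cyclic imine instead of auxiliary control): it sets out from 4 and returns at 12. Addition of 8 to aldehyde 4 gives 1-[2,6-bis(benzyloxy)-4-(methoxymethoxy)phenyl]-5-chloropentan-1-ol F6, and MnO2 oxidation gives the ketone 1-[2,6-bis(benzyloxy)-4-(methoxymethoxy)phenyl]-5-chloropentan-1-one F7. NaN3 in DMF gives 5-azido-1-[2,6-bis(benzyloxy)-4-(methoxymethoxy)phenyl]pentan-1-one F8, and PPh3 (Staudinger reduction, then intramolecular aza-Wittig) closes the cyclic imine 6-[2,6-bis(benzyloxy)-4-(methoxymethoxy)phenyl]-2,3,4,5-tetrahydropyridine F9. Asymmetric hydrogenation ([Ir(cod)Cl]2 with a chiral bisphosphine chosen for the (R)-amine, H2) or an imine reductase gives (R)-2-[2,6-bis(benzyloxy)-4-(methoxymethoxy)phenyl]piperidine F10, which enters the conditions of step 6 in place of 10.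

Step 13.
- What may go wrong: over-reduction by hydrogenolysis of the benzylic C2–O1 bond (opening of ring C) or of the benzylic C2'–N bond, slow turnover through binding of the amine to palladium, and base-induced opening at C2 of the free 5-hydroxyflavanone by its own amine if the product is left in warm protic solution.
- Fallback (Lewis-acid cleavage instead of reduction): it sets out from 21 and ends at 22. BCl3 with pentamethylbenzene as benzyl-cation scavenger in CH2Cl2 at −78 °C removes aryl benzyl ethers without a reducing agent, one further equivalent of BCl3 being consumed by the amine.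

Further compounds

F1 | step 9 | methyl (2R)-2-[2,6-bis(benzyloxy)-4-hydroxy-3-(1-hydroxyethyl)phenyl]piperidine-1-carboxylate (both carbinol epimers) | COC(=O)N1CCCC[C@@H]1c1c(OCc2ccccc2)cc(O)c(C(C)O)c1OCc1ccccc1
F2 | step 9 | methyl (R)-2-[3-acetyl-2,6-bis(benzyloxy)-4-hydroxyphenyl]piperidine-1-carboxylate | COC(=O)N1CCCC[C@@H]1c1c(OCc2ccccc2)cc(O)c(C(C)=O)c1OCc1ccccc1
F3 | step 9 | methyl (R)-2-{2,6-bis(benzyloxy)-3-[(2E)-3-(dimethylamino)prop-2-enoyl]-4-hydroxyphenyl}piperidine-1-carboxylate | COC(=O)N1CCCC[C@@H]1c1c(OCc2ccccc2)cc(O)c(C(=O)/C=C/N(C)C)c1OCc1ccccc1
F4 | step 9 | methyl (R)-2-[5,7-bis(benzyloxy)-4-oxo-4H-chromen-6-yl]piperidine-1-carboxylate | COC(=O)N1CCCC[C@@H]1c1c(OCc2ccccc2)cc2occc(=O)c2c1OCc1ccccc1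
F5 | step 9 | methyl (2R)-2-{(2S)-5,7-bis(benzyloxy)-2-[4-(benzyloxy)phenyl]-4-oxo-3,4-dihydro-2H-chromen-6-yl}piperidine-1-carboxylate | COC(=O)N1CCCC[C@@H]1c1c(OCc2ccccc2)cc2c(c1OCc1ccccc1)C(=O)C[C@@H](c1ccc(OCc3ccccc3)cc1)O2
F0 | step 11 | none | none
F6 | step 4 | 1-[2,6-bis(benzyloxy)-4-(methoxymethoxy)phenyl]-5-chloropentan-1-ol (racemic) | COCOc1cc(OCc2ccccc2)c(C(O)CCCCCl)c(OCc2ccccc2)c1
F7 | step 4 | 1-[2,6-bis(benzyloxy)-4-(methoxymethoxy)phenyl]-5-chloropentan-1-one | COCOc1cc(OCc2ccccc2)c(C(=O)CCCCCl)c(OCc2ccccc2)c1
F8 | step 4 | 5-azido-1-[2,6-bis(benzyloxy)-4-(methoxymethoxy)phenyl]pentan-1-one | COCOc1cc(OCc2ccccc2)c(C(=O)CCCCN=[N+]=[N-])c(OCc2ccccc2)c1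
F9 | step 4 | 6-[2,6-bis(benzyloxy)-4-(methoxymethoxy)phenyl]-2,3,4,5-tetrahydropyridine | COCOc1cc(OCc2ccccc2)c(C2=NCCCC2)c(OCc2ccccc2)c1
F10 | step 4 | (R)-2-[2,6-bis(benzyloxy)-4-(methoxymethoxy)phenyl]piperidine | N1CCCC[C@@H]1c1c(OCc2ccccc2)cc(OCOC)cc1OCc1ccccc1
F0 | step 13 | none | none
A1 | alternative 1 | methyl N-{5-[2,6-dihydroxy-4-(triisopropylsilyloxy)phenyl]-5-hydroxypentyl}carbamate (racemic) | COC(=O)NCCCCC(O)c1c(O)cc(O[Si](C(C)C)(C(C)C)C(C)C)cc1O
A2 | alternative 1 | methyl (R)-2-[2,6-dihydroxy-4-(triisopropylsilyloxy)phenyl]piperidine-1-carboxylate | COC(=O)N1CCCC[C@@H]1c1c(O)cc(O[Si](C(C)C)(C(C)C)C(C)C)cc1O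
A3 | alternative 2 | 1-[4-(benzyloxy)-2,6-bis(methoxymethoxy)phenyl]-5-chloropentan-1-one | COCOc1cc(OCc2ccccc2)cc(OCOC)c1C(=O)CCCCCl
A4 | alternative 2 | (R)-2-[4-(benzyloxy)-2,6-bis(methoxymethoxy)phenyl]piperidine | N1CCCC[C@@H]1c1c(OCOC)cc(OCc2ccccc2)cc1OCOC
A5 | alternative 3 | 3-(benzyloxy)cyclobut-2-en-1-one | O=C1C=C(OCc2ccccc2)C1
A6 | alternative 3 | tert-butyl (R)-2-{[tri(propan-2-yl)silyl]oxyethynyl}piperidine-1-carboxylate | CC(C)(C)OC(=O)N1CCCC[C@@H]1C#CO[Si](C(C)C)(C(C)C)C(C)C
A7 | alternative 3 | (R)-piperidine-2-carboxylic acid ((R)-pipecolic acid) | N1CCCC[C@@H]1C(=O)O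
A8 | alternative 3 | tert-butyl (R)-2-[4-(benzyloxy)-2-hydroxy-6-(triisopropylsilyloxy)phenyl]piperidine-1-carboxylate | CC(C)(C)OC(=O)N1CCCC[C@@H]1c1c(O)cc(OCc2ccccc2)cc1O[Si](C(C)C)(C(C)C)C(C)C
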